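The route cuts the C5–C11 bond of the cyclobutane (longipinane locants). One photochemical step, a Norrish–Yang reaction, turns a cis-fused bicyclo[5.4.0]undecan-5-one into the tricyclic cage. It exploits the C5 carbonyl, which sits axial on C4 of the six-membered ring and is therefore gamma to the C11 methylene through C4 and C10: it takes the syn-axial C11 hydrogen, and the 1,4-biradical closes the four-membered ring. The precursor carries C1 as a dioxolane, a saturated C2–C3 with the C3 methyl cis to C5, and both isovalerates already in place. It is built by a butenolide Diels–Alder reaction, reverse prenylation, ring-closing metathesis and directed oxymercuration.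

Key step: step 10

Remark (locants): C1–C11 are longipinane locants; the six-membered ring is C1–C2–C3–C4–C10–C11 and the seven-membered ring is C4–C5–C6–C7–C8–C9–C10. In every bicyclic or tricyclic compound H4 and the C10 methyl are cis, the C3 methyl is cis to C5, the C9 oxygen is trans to the C10 methyl, and the C7 oxygen is trans to the C9 oxygen.
Assumption (step 1): the ProPhenol antipode that gives the 4R carbinol is the one used; the S,S ligand is written.
Assumption (steps 6 to 8): 12, 13 and 15 are drawn as open hydroxy ketones; equilibrium with the C5/C9 hemiketal should not change the sense of any later step.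

Step 1
Reactants: 1 (E)-but-2-enal; 2 methyl propiolate
Product: 3 methyl (4R,5E)-4-hydroxyhept-5-en-2-ynoate
Conditions: Me2Zn, (S,S)-ProPhenol (20 mol%), Ph3PO (40 mol%), toluene, 4 °C
Reagents that add atoms: none
Why: Catalytic asymmetric alkynylation of an aldehyde by a zinc acetylide should give 1,2-addition to the enal, and the chiral dinuclear zinc catalyst sets the C9 carbinol as R.

Step 2
Reactants: 3 methyl (4R,5E)-4-hydroxyhept-5-en-2-ynoate
Product: 5 (5R)-4-methyl-5-[(E)-prop-1-enyl]furan-2(5H)-one, via hydroxy dienoate 4 (not isolated)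
Conditions: MeLi, CuI, THF, −78 °C; NH4Cl (aq), −78 °C to rt
Reagents that add atoms: lithium dimethylcuprate, [Li+].C[Cu-]C
Why: Cuprate conjugate addition to the ynoate is a syn carbometalation, so ester and carbinol end up cis on the new double bond and lactonise on work-up, while the C9 centre is not touched.

Step 3
Reactants: 6 (E)-pent-3-en-2-one
Product: 7 (E)-2-(tert-butyldimethylsilyloxy)penta-1,3-diene
Conditions: TBSOTf, Et3N, Et2O, 0 °C
Reagents that add atoms: tert-butyldimethylsilyl trifluoromethanesulfonate, CC(C)(C)[Si](C)(C)OS(=O)(=O)C(F)(F)F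
Why: Soft enolisation and O-silylation on the methyl side of the ketone (silyl enol ether formation) should give the cross-conjugated 2-silyloxydiene with the E alkene unchanged.

Step 4
Reactants: 5 (5R)-4-methyl-5-[(E)-prop-1-enyl]furan-2(5H)-one; 7 (E)-2-(tert-butyldimethylsilyloxy)penta-1,3-diene
Product: 9 cis-fused 3a,7-dimethyl-3-[(E)-prop-1-enyl]hexahydroisobenzofuran-1,5-dione, via silyl enol ether cycloadduct 8 (not isolated)
Conditions: toluene, BHT, 160 °C, sealed tube; then 1 M HCl, THF, 0 °C
Reagents that add atoms: none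
Why: In this Diels–Alder reaction the nucleophilic CH2 terminus of the 2-silyloxydiene bonds to the beta carbon C10, the diene adds anti to the propenyl group on C9 (setting C10 and C4 with H and methyl cis), the endo arrangement of the lactone under the diene places the C3 methyl cis to C5, and acid then frees the C1 ketone.

Step 5
Reactants: 9 cis-fused 3a,7-dimethyl-3-[(E)-prop-1-enyl]hexahydroisobenzofuran-1,5-dione
Product: 10 C1 ethylene ketal of keto lactone 9
Conditions: TMSOCH2CH2OTMS, TMSOTf (cat.), CH2Cl2, −78 °C
Reagents that add atoms: 1,2-bis(trimethylsilyloxy)ethane, C[Si](C)(C)OCCO[Si](C)(C)C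
Why: Silyl-triflate-catalysed ketalisation with the bis-silyl ether of ethylene glycol should mask the unhindered C1 ketone at low temperature without ionising the allylic lactone C9–O bond.

Step 6
Reactants: 10 C1 ethylene ketal of keto lactone 9; 11 prenylmagnesium chloride
Product: 12 1,1-ethylenedioxy-3,10-dimethyl-4-(2,2-dimethylbut-3-enoyl)-10-[(E)-1-hydroxybut-2-enyl]cyclohexane
Conditions: THF, −78 to −20 °C; NH4Cl (aq)
Reagents that add atoms: none
Why: Addition of the allylic Grignard reagent with allylic transposition (reverse prenylation through a six-membered transition state) joins the quaternary C6 to the lactone carbonyl C5, and the magnesium lactolate should resist a second addition, so the hindered C5 ketone and the free C9 alcohol appear on work-up.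

Step 7
Reactants: 12 1,1-ethylenedioxy-3,10-dimethyl-4-(2,2-dimethylbut-3-enoyl)-10-[(E)-1-hydroxybut-2-enyl]cyclohexane
Product: 13 1,1-ethylenedioxy-9-hydroxy-3,6,6,10-tetramethyl-cis-bicyclo[5.4.0]undec-7-en-5-one
Conditions: second-generation Grubbs catalyst RuCl2(=CHPh)(H2IMes)(PCy3) (5 mol%), CH2Cl2 (5 mM), 40 °C
Reagents that add atoms: none
Why: Ring-closing metathesis of the two alkenes held cis on C4 and C10 should close the seven-membered ring as the cis C7=C8 alkene with loss of propene.

Step 8
Reactants: 13 1,1-ethylenedioxy-9-hydroxy-3,6,6,10-tetramethyl-cis-bicyclo[5.4.0]undec-7-en-5-one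
Product: 15 1,1-ethylenedioxy-7,9-dihydroxy-3,6,6,10-tetramethyl-cis-bicyclo[5.4.0]undecan-5-one, via organomercurial acetate 14 (not isolated)
Conditions: Hg(OAc)2, THF/H2O (1:1), rt; then Bu3SnH, THF, 0 °C
Reagents that add atoms: water, O
Why: In this hydroxyl-directed oxymercuration–demercuration mercury should add to the alkene face syn to the C9 oxygen, water opens the mercurinium ion anti at C7 (the carbon remote from the electron-withdrawing C9–O bond), so the C7 hydroxyl comes out trans to the C9 hydroxyl, and the tin hydride replaces mercury at C8 by hydrogen without base or hydride that would harm the aldol-type C5/C7 array.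

Step 9
Reactants: 15 1,1-ethylenedioxy-7,9-dihydroxy-3,6,6,10-tetramethyl-cis-bicyclo[5.4.0]undecan-5-one; 16 isovaleric anhydride
Product: 17 1,1-ethylenedioxy-7,9-bis(3-methylbutanoyloxy)-3,6,6,10-tetramethyl-cis-bicyclo[5.4.0]undecan-5-one
Conditions: DMAP, Et3N, CH2Cl2, rt to 40 °C
Reagents that add atoms: none
Why: DMAP-catalysed acylation should esterify both secondary alcohols, and the C7 ester cannot eliminate because C6 bears no hydrogen.

Step 10
Reactants: 17 1,1-ethylenedioxy-7,9-bis(3-methylbutanoyloxy)-3,6,6,10-tetramethyl-cis-bicyclo[5.4.0]undecan-5-one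
Product: 18 1,1-ethylenedioxy-5-hydroxylongipinane-7,9-diyl bis(3-methylbutanoate)
Conditions: hν (300 nm, Pyrex), degassed MeCN (2 mM), 0 °C
Reagents that add atoms: none
Why: Excitation of the isolated C5 ketone (n,π*) should lead to 1,5-hydrogen transfer from C11 through the six-membered array O–C5–C4–C10–C11–H, and the 1,4-biradical (hydroxy radical at C5, radical at C11) collapses to the C5–C11 bond, which is the Norrish–Yang cyclisation of a ketone to a cyclobutanol. The four-membered ring closes by radical–radical combination across C5 and C11 inside the chair of the six-membered ring, not by attack on a π bond. C11 is fixed because hydrogen leaves and carbon enters on the same axial face, and C5 is fixed because C6 is tied to C10 through C7–C9 and must stay anti to the C1–C3 bridge, so the hydroxyl has to point syn. The selectivity needed is C11–H over the equally syn-axial C2–H, over the C9–H and C3-methyl hydrogens, and over alpha-cleavage beside C6: the C3 methyl cis to C5 holds the chair with C5 axial and the C10 methyl anti to it, only the C11-centred biradical can turn the p orbital on C5 toward its partner without swinging C6 and its methyl groups over the six-membered ring (the C2-centred biradical should return its hydrogen), the C9–H is deactivated by its acyloxy group, and the ketal at C1 with low temperature leaves C5 as the only chromophore and slows alpha-cleavage.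

Step 11
Reactants: 18 1,1-ethylenedioxy-5-hydroxylongipinane-7,9-diyl bis(3-methylbutanoate)
Product: 19 1,1-ethylenedioxy-5-(methoxyoxalyloxy)longipinane-7,9-diyl bis(3-methylbutanoate)
Conditions: ClC(O)CO2Me, DMAP, pyridine, CH2Cl2, 0 °C to rt
Reagents that add atoms: methyl chlorooxoacetate, COC(=O)C(=O)Cl
Why: Acylation of the hindered tertiary cyclobutanol by the small, very electrophilic acid chloride should give the mixed oxalate, and no elimination can compete because C4 and C11 are bridgeheads and C6 has no hydrogen.

Step 12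
Reactants: 19 1,1-ethylenedioxy-5-(methoxyoxalyloxy)longipinane-7,9-diyl bis(3-methylbutanoate)
Product: 20 1,1-ethylenedioxylongipinane-7,9-diyl bis(3-methylbutanoate)
Conditions: Bu3SnH, AIBN (cat.), toluene, 110 °C
Reagents that add atoms: none
Why: In this tin hydride deoxygenation of a tertiary methyl oxalate (Barton–McCombie type) the stannyl radical adds to the oxalate, the C5–O bond fragments, and the C5 cyclobutyl radical takes hydrogen on its only open face, syn to the C1–C3 bridge, which is the configuration of the target.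

Step 13
Reactants: 20 1,1-ethylenedioxylongipinane-7,9-diyl bis(3-methylbutanoate)
Product: 21 1-oxolongipinane-7,9-diyl bis(3-methylbutanoate)
Conditions: TsOH·H2O (cat.), acetone/H2O (10:1), 40 °C
Reagents that add atoms: water, O
Why: Acid-catalysed ketal hydrolysis should free the C1 ketone with the esters intact, and it comes after deoxygenation of C5 so that no retro-aldol opening of the four-membered ring is possible.

Step 14
Reactants: 21 1-oxolongipinane-7,9-diyl bis(3-methylbutanoate)
Product: 23 1-oxolongipin-2-ene-7,9-diyl bis(3-methylbutanoate) (CNP0192813.1), via trimethylsilyl enol ether 22 (not isolated)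
Conditions: TMSOTf, Et3N, CH2Cl2, 0 °C; then Pd(OAc)2, MeCN, rt
Reagents that add atoms: none
Why: In this Saegusa–Ito oxidation enolisation can only go toward C2 because C11 is a cyclobutane bridgehead, and palladium diacetate should convert the silyl enol ether by beta-hydride loss from C3 into the C2=C3 enone, which removes the auxiliary C3 centre.

Compound list
1 | (E)-but-2-enal | C/C=C/C=O | starting material
2 | methyl propiolate | C#CC(=O)OC | starting material
3 | methyl (4R,5E)-4-hydroxyhept-5-en-2-ynoate | C/C=C/[C@@H](O)C#CC(=O)OC | intermediate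
4 | methyl (2Z,4R,5E)-4-hydroxy-3-methylhepta-2,5-dienoate | C/C=C/[C@@H](O)/C(C)=C\C(=O)OC | intermediate
5 | (5R)-4-methyl-5-[(E)-prop-1-enyl]furan-2(5H)-one | C/C=C/[C@H]1OC(=O)C=C1C | intermediate
6 | (E)-pent-3-en-2-one | C/C=C/C(C)=O | starting material
7 | (E)-2-(tert-butyldimethylsilyloxy)penta-1,3-diene | C=C(O[Si](C)(C)C(C)(C)C)/C=C/C | intermediate
8 | cis-fused 5-(tert-butyldimethylsilyloxy)-3a,7-dimethyl-3-[(E)-prop-1-enyl]-3a,4,7,7a-tetrahydroisobenzofuran-1(3H)-one; propenyl cis to the 3a-methyl, 7-methyl cis to the lactone carbonyl | C[C@@H]1C=C(O[Si](C)(C)C(C)(C)C)C[C@]2(C)[C@H](OC(=O)[C@H]12)/C=C/C | intermediate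
9 | cis-fused 3a,7-dimethyl-3-[(E)-prop-1-enyl]hexahydroisobenzofuran-1,5-dione; same relative configuration as 8 | C[C@@H]1CC(=O)C[C@]2(C)[C@H](OC(=O)[C@H]12)/C=C/C | intermediate
10 | C1 (isobenzofuranone C5) ethylene ketal of 9 | C[C@@H]1CC3(OCCO3)C[C@]2(C)[C@H](OC(=O)[C@H]12)/C=C/C | intermediate
11 | prenylmagnesium chloride (3-methylbut-2-enylmagnesium chloride) | CC(C)=CC[Mg]Cl | starting material
12 | 1,1-ethylenedioxy-3,10-dimethyl-4-(2,2-dimethylbut-3-enoyl)-10-[(E)-1-hydroxybut-2-enyl]cyclohexane (longipinane locants; acyl on C4 cis to the C9 chain and to the C3 methyl) | C[C@@H]1CC3(OCCO3)C[C@](C)([C@H](O)/C=C/C)[C@@H]1C(=O)C(C)(C)C=C | intermediate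
13 | 1,1-ethylenedioxy-9-hydroxy-3,6,6,10-tetramethyl-cis-bicyclo[5.4.0]undec-7-en-5-one | C[C@@H]1CC4(OCCO4)C[C@]2(C)[C@H](O)/C=C\C(C)(C)C(=O)[C@H]12 | intermediate
14 | 8-(acetoxymercurio)-1,1-ethylenedioxy-7,9-dihydroxy-3,6,6,10-tetramethyl-cis-bicyclo[5.4.0]undecan-5-one; mercury cis to the C9 hydroxyl, C7 hydroxyl trans to both | C[C@@H]1CC4(OCCO4)C[C@]2(C)[C@H](O)[C@H]([Hg]OC(C)=O)[C@@H](O)C(C)(C)C(=O)[C@H]12 | intermediate
15 | 1,1-ethylenedioxy-7,9-dihydroxy-3,6,6,10-tetramethyl-cis-bicyclo[5.4.0]undecan-5-one (7,9-trans diol) | C[C@@H]1CC4(OCCO4)C[C@]2(C)[C@H](O)C[C@@H](O)C(C)(C)C(=O)[C@H]12 | intermediate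
16 | isovaleric anhydride (3-methylbutanoic anhydride) | CC(C)CC(=O)OC(=O)CC(C)C | starting material
17 | 1,1-ethylenedioxy-7,9-bis(3-methylbutanoyloxy)-3,6,6,10-tetramethyl-cis-bicyclo[5.4.0]undecan-5-one (precursor of the key step) | C[C@@H]1CC4(OCCO4)C[C@]2(C)[C@H](OC(=O)CC(C)C)C[C@@H](OC(=O)CC(C)C)C(C)(C)C(=O)[C@H]12 | intermediate
18 | 1,1-ethylenedioxy-5-hydroxylongipinane-7,9-diyl bis(3-methylbutanoate); C5 hydroxyl syn to the C1–C3 bridge | C[C@@H]1CC4(OCCO4)[C@@H]2[C@]3(O)[C@H]1[C@@]2(C)[C@H](OC(=O)CC(C)C)C[C@@H](OC(=O)CC(C)C)C3(C)C | intermediate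
19 | 1,1-ethylenedioxy-5-(methoxyoxalyloxy)longipinane-7,9-diyl bis(3-methylbutanoate) | C[C@@H]1CC4(OCCO4)[C@@H]2[C@]3(OC(=O)C(=O)OC)[C@H]1[C@@]2(C)[C@H](OC(=O)CC(C)C)C[C@@H](OC(=O)CC(C)C)C3(C)C | intermediate
20 | 1,1-ethylenedioxylongipinane-7,9-diyl bis(3-methylbutanoate) | C[C@@H]1CC4(OCCO4)[C@@H]2[C@@H]3[C@H]1[C@@]2(C)[C@H](OC(=O)CC(C)C)C[C@@H](OC(=O)CC(C)C)C3(C)C | intermediate
21 | 1-oxolongipinane-7,9-diyl bis(3-methylbutanoate) | C[C@@H]1CC(=O)[C@@H]2[C@@H]3[C@H]1[C@@]2(C)[C@H](OC(=O)CC(C)C)C[C@@H](OC(=O)CC(C)C)C3(C)C | intermediate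
22 | 1-(trimethylsilyloxy)longipin-1-ene-7,9-diyl bis(3-methylbutanoate) | C[C@@H]1C=C(O[Si](C)(C)C)[C@@H]2[C@@H]3[C@H]1[C@@]2(C)[C@H](OC(=O)CC(C)C)C[C@@H](OC(=O)CC(C)C)C3(C)C | intermediate
23 | 1-oxolongipin-2-ene-7,9-diyl bis(3-methylbutanoate), CNP0192813.1 | CC1=CC(=O)[C@@H]2[C@@H]3[C@H]1[C@@]2(C)[C@H](OC(=O)CC(C)C)C[C@@H](OC(=O)CC(C)C)C3(C)C | target

Total step count: 14. Longest linear sequence: 13 steps (steps 1, 2 and 4 to 14; step 3 makes the diene in a side branch).

Steps most likely to fail

Step 10. Hydrogen transfer may start from the other syn-axial position (C2), alpha-cleavage of the C5–C6 bond may come first, or the biradical may fragment instead of closing. The fallback sets out from 17 and comes back at 21, replacing steps 10 to 13 by an anionic closure of the same C5–C11 bond. SmI2, i-PrOH, THF should reduce the C5 ketone under thermodynamic control to the C5 alcohol F1 with its hydroxyl on the face away from C11. MsCl, Et3N, CH2Cl2 gives the mesylate F2. TsOH, acetone/H2O frees the C1 ketone as keto mesylate F3. KHMDS, THF, −78 °C to rt then closes the four-membered ring by intramolecular enolate alkylation: the C11 enolate displaces the C5 mesylate with inversion, and the C2 enolate cannot reach the back side of C5. This gives 21.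

Step 4. Bond formation at the fully substituted beta carbon C10 may be too slow, so that the butenolide isomerises through its furanol tautomer at the temperature needed, and endo selectivity may erode. The fallback sets out from 5 and comes back at 9, building the quaternary centre by cuprate addition and the six-membered ring by two polar steps. AllylMgBr, CuBr·SMe2, TMSCl, THF, −78 °C should add the allyl group to C10 anti to the propenyl group and give allyl lactone F4. Tsuji–Wacker oxidation (PdCl2, CuCl, O2, DMF/H2O) of the terminal alkene gives methyl ketone F5. LDA then acetaldehyde at −78 °C gives aldol F6, and MsCl with excess Et3N dehydrates it to E enone F7. Catalytic t-BuOK in THF closes the ring by intramolecular Michael addition of the lactone enolate (C4) to C3. This gives 9 when the lactone lies under the enone as in the cycloaddition; a C3 epimer formed alongside would be separated.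

Step 8. The hydroxyl direction may be lost, so that mercury adds from the other face, or water may open the mercurinium ion at C8 because C7 is neopentylic. The fallback sets out from 13 and comes back at 15 and sets C7 by reduction instead of addition. Tsuji–Wacker oxidation (PdCl2, CuCl, O2, DMF/H2O) should place the carbonyl at C7, remote from the C9 oxygen, and give hydroxy diketone F8. Me4N[BH(OAc)3], MeCN/AcOH, −20 °C (Evans–Saksena reduction) then delivers hydride from the boron bound to the C9 oxygen to the same face of C7, which gives the trans diol 15 and leaves the C5 ketone alone.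

Further compounds
F1 | step 10 | 1,1-ethylenedioxy-5-hydroxy-3,6,6,10-tetramethyl-cis-bicyclo[5.4.0]undecane-7,9-diyl bis(3-methylbutanoate), C5 hydroxyl on the face away from C11 | C[C@@H]1CC4(OCCO4)C[C@]2(C)[C@H](OC(=O)CC(C)C)C[C@@H](OC(=O)CC(C)C)C(C)(C)[C@@H](O)[C@H]12
F2 | step 10 | C5 methanesulfonate of F1 | C[C@@H]1CC4(OCCO4)C[C@]2(C)[C@H](OC(=O)CC(C)C)C[C@@H](OC(=O)CC(C)C)C(C)(C)[C@@H](OS(C)(=O)=O)[C@H]12
F3 | step 10 | 5-(methylsulfonyloxy)-1-oxo-3,6,6,10-tetramethyl-cis-bicyclo[5.4.0]undecane-7,9-diyl bis(3-methylbutanoate) | C[C@@H]1CC(=O)C[C@]2(C)[C@H](OC(=O)CC(C)C)C[C@@H](OC(=O)CC(C)C)C(C)(C)[C@@H](OS(C)(=O)=O)[C@H]12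
F4 | step 4 | 4-allyl-4-methyl-5-[(E)-prop-1-enyl]dihydrofuran-2(3H)-one, allyl trans to propenyl | C=CC[C@@]1(C)CC(=O)O[C@@H]1/C=C/C
F5 | step 4 | 4-methyl-4-(2-oxopropyl)-5-[(E)-prop-1-enyl]dihydrofuran-2(3H)-one | CC(=O)C[C@@]1(C)CC(=O)O[C@@H]1/C=C/C
F6 | step 4 | 4-(4-hydroxy-2-oxopentyl)-4-methyl-5-[(E)-prop-1-enyl]dihydrofuran-2(3H)-one, both carbinol epimers | CC(O)CC(=O)C[C@@]1(C)CC(=O)O[C@@H]1/C=C/C
F7 | step 4 | 4-methyl-4-[(E)-2-oxopent-3-enyl]-5-[(E)-prop-1-enyl]dihydrofuran-2(3H)-one | C/C=C/C(=O)C[C@@]1(C)CC(=O)O[C@@H]1/C=C/C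
F8 | step 8 | 1,1-ethylenedioxy-9-hydroxy-3,6,6,10-tetramethyl-cis-bicyclo[5.4.0]undecane-5,7-dione | C[C@@H]1CC4(OCCO4)C[C@]2(C)[C@H](O)CC(=O)C(C)(C)C(=O)[C@H]12
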